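**Retrosynthetic overview**

1. Target 15 ⇐ global O-debenzylation of 14 ⇐ 3-O-acylation of 5,7,3',4'-tetra-O-benzyl-(−)-epicatechin 12 with 4-(benzyloxy)benzoyl chloride 13.
2. Key disconnection C2–C1' (pyran C ring to catechol B ring): 12 ⇐ (3R)-lactol 8 + arylboronic acid 9, by boron-tethered cis-arylation of the C2 oxocarbenium ion.
3. Enabling feature: C2 is the only C-ring carbon bonded to the ring oxygen O1, so as a hemiacetal carbon it ionises to an O1-stabilised cation. The oxygen on the neighbouring C3 is cis to the aryl group in the target and can hold the boron that delivers the B ring. The migrating carbon C1' is para to O4'.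
4. 8 ⇐ L-proline/nitrosobenzene α-aminoxylation of lactol 5 (sets C3) ⇐ DIBAL-H ⇐ dihydrocoumarin 4 ⇐ 5,7-dihydroxycoumarin 1.
5. Ring order: the A and C rings are bought fused in coumarin 1 and only adjusted in oxidation level (steps 2–4); the B ring is joined in step 5 and the benzoate ring in step 6; no ring is built de novo.

Key step: step 5

Assumption: compounds 1, 2, 6, 9 and 13 are purchased; the anomeric carbon C2 of lactols 5, 7 and 8 is configurationally labile and is erased in step 5, so it is left undefined.

**Step 1**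
Reactants: 1 5,7-dihydroxycoumarin; 2 benzyl bromide
Product: 3 5,7-bis(benzyloxy)coumarin
Conditions: BnBr (2.4 equiv), K2CO3, DMF, 60 °C
Reagents that add atoms: benzyl bromide, BrCc1ccccc1
Why: Williamson ether synthesis, in which the two phenoxides of the conjugated coumarin should be O-alkylated cleanly; no stereocentre is formed.

**Step 2**
Reactants: 3 5,7-bis(benzyloxy)coumarin
Product: 4 5,7-bis(benzyloxy)chroman-2-one
Conditions: H2 (1 atm), 5% Pd/C(en) (ethylenediamine-poisoned), THF, rt
Reagents that add atoms: none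
Why: Chemoselective heterogeneous hydrogenation, in which the amine-poisoned catalyst should saturate the conjugated C3=C4 bond but be too deactivated to hydrogenolyse aryl benzyl ethers; no stereocentre is formed.

**Step 3**
Reactants: 4 5,7-bis(benzyloxy)chroman-2-one
Product: 5 5,7-bis(benzyloxy)chroman-2-ol
Conditions: DIBAL-H (1.05 equiv), CH2Cl2, −78 °C; Rochelle salt work-up
Reagents that add atoms: none
Why: Partial reduction of a lactone to a lactol, in which the tetrahedral aluminium hemiacetal should persist at −78 °C until work-up; C2 forms as an inconsequential anomeric mixture.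

**Step 4**
Reactants: 5 5,7-bis(benzyloxy)chroman-2-ol; 6 nitrosobenzene
Product: 8 (3R)-5,7-bis(benzyloxy)chroman-2,3-diol, via 3-anilinooxy lactol 7 (not isolated)
Conditions: L-proline (30 mol %), PhNO (slow addition), MeCN, −20 °C; then AcOH, Zn dust, 0 °C → rt; cold dilute HCl wash
Reagents that add atoms: nitrosobenzene, O=Nc1ccccc1
Why: Proline-catalysed enantioselective α-aminoxylation (nitroso aldol reaction) of the ring-opened 3-arylpropanal form of the lactol, in which L-proline should direct oxygen to the enamine face that gives the (R)-α-oxy aldehyde (C3), which recloses to the lactol and is thereby shielded from racemisation, followed by reductive N–O cleavage with zinc in acetic acid.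

**Step 5**
Reactants: 8 (3R)-5,7-bis(benzyloxy)chroman-2,3-diol; 9 3,4-bis(benzyloxy)phenylboronic acid
Product: 12 5,7,3',4'-tetra-O-benzyl-(−)-epicatechin, via cyclic 2,3-O-arylboronate 10 (not isolated), via 3-O-dihydroxyboryl ether 11 (not isolated)
Conditions: 9 (1.5 equiv), CH2Cl2/HFIP (4:1), 0.02 M, rt; then Yb(OTf)3 (10 mol %), −20 → 0 °C; aq. NaHCO3/sorbitol work-up
Reagents that add atoms: 3,4-bis(benzyloxy)phenylboronic acid, OB(O)c1ccc(OCc2ccccc2)c(OCc2ccccc2)c1
Why: Proposed new method: boronic acid 9 condenses with the cis-lactol form of 8 to the cyclic boronate 10, the Lewis acid ionises its C2–O bond to the O1-stabilised oxocarbenium ion while boron stays on O3, and after uptake of water the tetracoordinate boronate passes its electron-rich aryl group (migrating carbon C1' para to O4') from boron to C2 through a five-membered transition state (C2–C3–O3–B–C1') to give borate 11, which work-up hydrolyses to 12. The closest known reaction types are the Petasis borono-Mannich reaction of α-hydroxy aldehydes, the hydroxyl-directed cis-addition of boronates to cyclic N-acyliminium ions and the Lewis-acid-promoted addition of aryl boronates to 2-alkoxy-2H-chromenes; the transfer to a saturated 3-hydroxychroman-2-yl cation has not been shown. No ring of the product is closed: only the transient dioxaborolane of 10 forms by condensation and is opened again. The new stereocentre C2 is controlled by the C3 stereocentre through the boron tether, since the aryl group can only arrive on the face that bears O3, which gives the 2,3-cis (2R,3R) flavan whichever anomer of 8 ionises. The step needs the intramolecular transfer to outrun Friedel–Crafts capture of the cation by the A ring (C6, C8) of a second molecule and attack anti to O3; high dilution and the fact that only the O3-bound boronate is a competent aryl donor should secure this.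

**Step 6**
Reactants: 12 5,7,3',4'-tetra-O-benzyl-(−)-epicatechin; 13 4-(benzyloxy)benzoyl chloride
Product: 14 5,7,3',4'-tetra-O-benzyl-(−)-epicatechin 3-O-[4-(benzyloxy)benzoate]
Conditions: 13 (1.5 equiv), Et3N, DMAP (20 mol %), CH2Cl2, 0 °C → rt
Reagents that add atoms: 4-(benzyloxy)benzoyl chloride, O=C(Cl)c1ccc(OCc2ccccc2)cc1
Why: DMAP-catalysed acylation (nucleophilic catalysis) of the hindered axial 3-OH by the acid chloride, a reaction type well established for 3-O-aroylation of benzyl-protected epicatechin; no stereocentre is touched.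

**Step 7**
Reactants: 14 5,7,3',4'-tetra-O-benzyl-(−)-epicatechin 3-O-[4-(benzyloxy)benzoate]
Product: 15 epicatechin 3-O-p-hydroxybenzoate
Conditions: H2 (1 atm), 20% Pd(OH)2/C, THF/MeOH (1:1), rt
Reagents that add atoms: none
Why: Global hydrogenolysis of the five benzyl ethers, under which the aryl ester and the C2–O1 bond of the flavan should persist; both stereocentres are untouched.

**Compound list**

1 | 5,7-dihydroxycoumarin | O=C1C=Cc2c(O)cc(O)cc2O1 | starting material
2 | benzyl bromide | BrCc1ccccc1 | starting material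
3 | 5,7-bis(benzyloxy)coumarin | O=C1C=Cc2c(OCc3ccccc3)cc(OCc3ccccc3)cc2O1 | intermediate
4 | 5,7-bis(benzyloxy)chroman-2-one | O=C1CCc2c(OCc3ccccc3)cc(OCc3ccccc3)cc2O1 | intermediate
5 | 5,7-bis(benzyloxy)chroman-2-ol (racemic lactol) | OC1CCc2c(OCc3ccccc3)cc(OCc3ccccc3)cc2O1 | intermediate
6 | nitrosobenzene | O=Nc1ccccc1 | starting material
7 | (3R)-3-(anilinooxy)-5,7-bis(benzyloxy)chroman-2-ol (C2 epimers, not isolated) | c1ccccc1NO[C@@H]1Cc2c(OCc3ccccc3)cc(OCc3ccccc3)cc2OC1O | intermediate
8 | (3R)-5,7-bis(benzyloxy)chroman-2,3-diol (C2 epimers) | O[C@@H]1Cc2c(OCc3ccccc3)cc(OCc3ccccc3)cc2OC1O | intermediate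
9 | 3,4-bis(benzyloxy)phenylboronic acid | OB(O)c1ccc(OCc2ccccc2)c(OCc2ccccc2)c1 | starting material
10 | (2S,3R)-5,7-bis(benzyloxy)chroman-2,3-diyl [3,4-bis(benzyloxy)phenyl]boronate, cis-fused dioxaborolane (not isolated) | O1[C@@H]2Cc3c(OCc4ccccc4)cc(OCc4ccccc4)cc3O[C@@H]2OB1c1ccc(OCc2ccccc2)c(OCc2ccccc2)c1 | intermediate
11 | (2R,3R)-5,7,3',4'-tetra-O-benzylepicatechin 3-O-boric acid monoester (not isolated) | OB(O)O[C@@H]1Cc2c(OCc3ccccc3)cc(OCc3ccccc3)cc2O[C@@H]1c1ccc(OCc2ccccc2)c(OCc2ccccc2)c1 | intermediate
12 | 5,7,3',4'-tetra-O-benzyl-(−)-epicatechin, (2R,3R), 2,3-cis | O[C@@H]1Cc2c(OCc3ccccc3)cc(OCc3ccccc3)cc2O[C@@H]1c1ccc(OCc2ccccc2)c(OCc2ccccc2)c1 | intermediate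
13 | 4-(benzyloxy)benzoyl chloride | O=C(Cl)c1ccc(OCc2ccccc2)cc1 | starting material
14 | 5,7,3',4'-tetra-O-benzyl-(−)-epicatechin 3-O-[4-(benzyloxy)benzoate], (2R,3R) | O=C(O[C@@H]1Cc2c(OCc3ccccc3)cc(OCc3ccccc3)cc2O[C@@H]1c1ccc(OCc2ccccc2)c(OCc2ccccc2)c1)c1ccc(OCc2ccccc2)cc1 | intermediate
15 | epicatechin 3-O-p-hydroxybenzoate, (2R,3R) | O=C(O[C@@H]1Cc2c(O)cc(O)cc2O[C@@H]1c1ccc(O)c(O)c1)c1ccc(O)cc1 | target

**Step count and risks**

Total step count: 7. Longest linear sequence: 7 steps (1 → 3 → 4 → 5 → 8 → 12 → 14 → 15).

Steps most likely to fail: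

Step 5 (Proposed new method). The cyclic boronate may resist ionisation, the oxocarbenium ion may lose the C3 proton and isomerise to the chroman-3-one, or the cation may be captured by the electron-rich A ring of a second molecule before the aryl group is transferred. The fallback uses known chemistry, sets out from 3 and returns at 12. Coumarin 3 is reduced with DIBAL-H at −78 °C to 5,7-bis(benzyloxy)-2H-chromen-2-ol F1, which is acetalised with ethanol and PPTS to 5,7-bis(benzyloxy)-2-ethoxy-2H-chromene F2. Boronic acid 9 is esterified with ethanol (toluene azeotrope) to diethyl [3,4-bis(benzyloxy)phenyl]boronate F3. Enantioselective addition of F3 to F2, catalysed by a tartaric-acid-derived hydroxy acid amide with a lanthanide triflate co-catalyst (catalyst enantiomer chosen for the 2S product), should give (S)-5,7-bis(benzyloxy)-2-[3,4-bis(benzyloxy)phenyl]-2H-chromene F4. Hydroboration–oxidation (BH3·SMe2, then NaOH/H2O2) anti to the aryl group should give 5,7,3',4'-tetra-O-benzyl-(+)-catechin F5 (2R,3S). Dess–Martin oxidation should give (2R)-5,7,3',4'-tetra-O-benzylflavan-3-one F6, and L-Selectride at −78 °C, attacking anti to the aryl group, should give the 2,3-cis alcohol 12.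

Step 4. Enamine formation from the predominantly closed lactol may be slow, nitrosobenzene may be consumed by N-attack or by the electron-rich arene, and the aniline released may condense with the hydroxy aldehyde. The fallback sets out from 4 and returns at 8. The potassium enolate of lactone 4 (KHMDS, THF, −78 °C) is hydroxylated with the enantiomer of (camphorsulfonyl)oxaziridine that delivers (R)-5,7-bis(benzyloxy)-3-hydroxychroman-2-one F7, with crystallisation to raise the enantiomeric purity if needed. DIBAL-H at −78 °C then reduces F7 to lactol 8.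

Step 2. Hydrogenolytic loss of aryl benzyl ethers may accompany saturation of the C3=C4 bond. The fallback sets out from 1 and returns at 4. Coumarin 1 is hydrogenated before protection (H2, Pd/C, EtOAc/EtOH) to 5,7-dihydroxychroman-2-one F8, which is then benzylated (BnBr, K2CO3, acetone) to 4.

**Further compounds**

F1 | step 5 | 5,7-bis(benzyloxy)-2H-chromen-2-ol | OC1C=Cc2c(OCc3ccccc3)cc(OCc3ccccc3)cc2O1
F2 | step 5 | 5,7-bis(benzyloxy)-2-ethoxy-2H-chromene (racemic) | CCOC1C=Cc2c(OCc3ccccc3)cc(OCc3ccccc3)cc2O1
F3 | step 5 | diethyl [3,4-bis(benzyloxy)phenyl]boronate | CCOB(OCC)c1ccc(OCc2ccccc2)c(OCc2ccccc2)c1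
F4 | step 5 | (S)-5,7-bis(benzyloxy)-2-[3,4-bis(benzyloxy)phenyl]-2H-chromene | C1=Cc2c(OCc3ccccc3)cc(OCc3ccccc3)cc2O[C@@H]1c1ccc(OCc2ccccc2)c(OCc2ccccc2)c1
F5 | step 5 | 5,7,3',4'-tetra-O-benzyl-(+)-catechin, (2R,3S) | O[C@H]1Cc2c(OCc3ccccc3)cc(OCc3ccccc3)cc2O[C@@H]1c1ccc(OCc2ccccc2)c(OCc2ccccc2)c1
F6 | step 5 | (2R)-5,7,3',4'-tetra-O-benzylflavan-3-one | O=C1Cc2c(OCc3ccccc3)cc(OCc3ccccc3)cc2O[C@@H]1c1ccc(OCc2ccccc2)c(OCc2ccccc2)c1
F7 | step 4 | (R)-5,7-bis(benzyloxy)-3-hydroxychroman-2-one | O[C@@H]1Cc2c(OCc3ccccc3)cc(OCc3ccccc3)cc2OC1=O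
F8 | step 2 | 5,7-dihydroxychroman-2-one | O=C1CCc2c(O)cc(O)cc2O1
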